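**Strategy.** The route rests on disconnecting the C5–C6 bond (longipinane numbering), where the gem-dimethyl quaternary carbon C6 of the seven-membered ring (C5–C6–C7–C8–C9–C10–C11) meets the cyclobutane methine C5. A bicyclo[3.1.1]heptan-6-one, made by an intramolecular ketene–alkene (2+2) cycloaddition under control of the C3 methyl stereocentre, carries on C10 the C9–C8–C7 chain ending in the isopropenyl carbon C6. Its cyclobutanone N-tosylhydrazone undergoes an iron-hydride-initiated radical reductive alkylation. In one operation this forms the C6 quaternary centre, the C5–H stereocentre and the seven-membered ring, which spans the 1,3-positions of the cyclobutane. The cis-8,9-diol follows by ring-controlled oxidation and reduction.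

Key step: step 12

Remark: locants are the longipinane locants of 33 (C1 ketone carbon, C3 CH–CH3, C4/C11 cyclobutane bridgeheads, C5 cyclobutane CH, C6 CMe2, C7 CHOH, C8/C9 angelate carbons, C10 quaternary cyclobutane carbon) and are used for the same carbons in every intermediate. The C1 carbinol centre made in step 5 is carried as both epimers (it becomes the ketone in step 17) and is left undefined in the SMILES of 10–14, 16–27 and 30–32.

Step 1
Reactants: 1 (R)-4-methoxy-2-methyl-4-oxobutanoic acid
Product: 2 methyl (R)-4-hydroxy-3-methylbutanoate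
Conditions: BH3·SMe2, THF, 0 °C to rt; MeOH quench
Reagents that add atoms: none
Why: Chemoselective borane reduction of the carboxylic acid beside the methyl ester should give the hydroxy ester without touching the C3 stereocentre, which is used at once to avoid lactonisation.

Step 2
Reactants: 2 methyl (R)-4-hydroxy-3-methylbutanoate; 3 2-(triphenylphosphoranylidene)propanal
Product: 5 methyl (3R,4E)-3,5-dimethyl-6-oxohex-4-enoate, via aldehyde 4 (not isolated)
Conditions: Dess–Martin periodinane, CH2Cl2, 0 °C to rt; then 3, 40 °C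
Reagents that add atoms: none
Why: Dess–Martin oxidation followed in the same flask by Wittig olefination with the stabilised formyl ylide should give the (E)-2-methyl enal (C4=C10), the neutral conditions sparing the α-stereocentre of the aldehyde.

Step 3
Reactants: 5 methyl (3R,4E)-3,5-dimethyl-6-oxohex-4-enoate
Product: 6 methyl (3R,4E)-3,5-dimethylhepta-4,6-dienoate
Conditions: Ph3PCH3Br, KN(SiMe3)2, THF, −78 °C to 0 °C
Reagents that add atoms: methyltriphenylphosphonium bromide, C[P+](c1ccccc1)(c1ccccc1)c1ccccc1.[Br-]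
Why: Wittig methylenation of the aldehyde (much faster than attack on the ester) installs the vinyl group that later becomes C9 and C8 and leaves the E trisubstituted alkene unchanged.

Step 4
Reactants: 6 methyl (3R,4E)-3,5-dimethylhepta-4,6-dienoate
Product: 7 (3R,4E)-3,5-dimethylhepta-4,6-dienal
Conditions: i-Bu2AlH, CH2Cl2, −78 °C; aq. KNaC4H4O6 (potassium sodium tartrate)
Reagents that add atoms: none
Why: Partial reduction of the methyl ester through the stable aluminium hemiacetal at low temperature should stop at the aldehyde (C1), whose stereocentre is β and cannot epimerise.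

Step 5
Reactants: 7 (3R,4E)-3,5-dimethylhepta-4,6-dienal; 8 ethoxyethyne
Product: 10 (5R,6E)-1-ethoxy-5,7-dimethylnona-6,8-dien-1-yn-3-ol (both C3 epimers), via lithium ethoxyacetylide 9 (not isolated)
Conditions: 8, n-BuLi, THF, −78 °C; then 7, −78 °C; H2O
Reagents that add atoms: none
Why: Acetylide addition to the aldehyde attaches the two carbons that become C11 and C5 as a latent ketene; the new carbinol centre (C1) need not be controlled.

Step 6
Reactants: 10 (5R,6E)-1-ethoxy-5,7-dimethylnona-6,8-dien-1-yn-3-ol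
Product: 11 tert-butyl{[(5R,6E)-1-ethoxy-5,7-dimethylnona-6,8-dien-1-yn-3-yl]oxy}dimethylsilane
Conditions: TBSCl, imidazole, DMF, rt
Reagents that add atoms: tert-butyldimethylsilyl chloride, CC(C)(C)[Si](C)(C)Cl
Why: Standard silylation masks the C1 hydroxyl so that it cannot trap the ketene of the next step.

Step 7
Reactants: 11 tert-butyl{[(5R,6E)-1-ethoxy-5,7-dimethylnona-6,8-dien-1-yn-3-yl]oxy}dimethylsilane
Product: 13 2-(tert-butyldimethylsilyloxy)-4,7-dimethyl-7-vinylbicyclo[3.1.1]heptan-6-one (C5 cyclobutanone; C3 methyl on the side of the carbonyl bridge; C10 methyl syn and vinyl anti to the C1–C3 bridge), via aldoketene 12 (not isolated)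
Conditions: toluene (0.005 M), sealed tube, 130 °C
Reagents that add atoms: none
Why: Thermal retro-ene loss of ethene from the 1-ethoxyalkyne gives ketene 12, whose intramolecular ketene–alkene (2+2) cycloaddition (carbonyl carbon to C4, α-carbon to the cation-stabilising C10) closes the bicyclo[3.1.1]heptanone; the retained E geometry places the C10 methyl syn and the vinyl anti to the three-carbon bridge, and allylic 1,3-strain at C3 (methyl turned away from the C10 methyl) selects the alkene face.

Step 8
Reactants: 13 2-(tert-butyldimethylsilyloxy)-4,7-dimethyl-7-vinylbicyclo[3.1.1]heptan-6-one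
Product: 14 7-acetyl-2-(tert-butyldimethylsilyloxy)-4,7-dimethylbicyclo[3.1.1]heptan-6-one (C9 methyl ketone)
Conditions: PdCl2 (10 mol %), CuCl, O2 (1 atm), DMF/H2O 7:1, rt
Reagents that add atoms: water, O
Why: Tsuji–Wacker oxidation (Markovnikov hydroxypalladation by divalent palladium) should turn the vinyl group on the quaternary C10 into the methyl ketone without affecting the non-enolisable cyclobutanone.

Step 9
Reactants: 14 7-acetyl-2-(tert-butyldimethylsilyloxy)-4,7-dimethylbicyclo[3.1.1]heptan-6-one; 15 methacrolein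
Product: 18 7-[(3R)-3-hydroxy-4-methylpent-4-enoyl]-2-(tert-butyldimethylsilyloxy)-4,7-dimethylbicyclo[3.1.1]heptan-6-one, via enol diisopinocampheylborinate 16 (not isolated), via boron aldolate 17 (not isolated)
Conditions: (−)-Ipc2BCl, Et3N, Et2O, 0 °C; then 15, −78 to −20 °C; pH 7 buffer/MeOH (no peroxide)
Reagents that add atoms: none
Why: Boron-mediated aldol reaction of the only enolisable carbonyl (the methyl ketone) forms the C8–C7 bond, the isopinocampheyl ligands directing attack on the re face of the aldehyde to set the (7R) carbinol by reagent control; a non-oxidative work-up avoids Baeyer–Villiger cleavage of the cyclobutanone.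

Step 10
Reactants: 18 7-[(3R)-3-hydroxy-4-methylpent-4-enoyl]-2-(tert-butyldimethylsilyloxy)-4,7-dimethylbicyclo[3.1.1]heptan-6-one
Product: 19 triethylsilyl ether of 18 (7-OTES)
Conditions: Et3SiCl, imidazole, DMF, 0 °C to rt
Reagents that add atoms: chlorotriethylsilane, CC[Si](Cl)(CC)CC
Why: Silylation protects the C7 hydroxyl, which must stay masked while C8 and C9 are later acylated and serves as the steric control element for the C8 oxidation.

Step 11
Reactants: 19 triethylsilyl ether of 18
Product: 20 C5 N-tosylhydrazone of 19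
Conditions: TsNHNH2 (1.05 equiv), MeOH, rt
Reagents that add atoms: p-toluenesulfonyl hydrazide, Cc1ccc(cc1)S(=O)(=O)NN
Why: Hydrazone condensation should occur selectively at the strain-activated cyclobutanone, the C9 ketone being a slow-reacting tert-alkyl (pinacolone-type) ketone.

Step 12
Reactants: 20 C5 N-tosylhydrazone of 19
Product: 23 1-(tert-butyldimethylsilyloxy)-7-(triethylsilyloxy)longipinan-9-one (configured as 33 at C3/C4/C5/C7/C10/C11), via ring-closed tosylhydrazide 21 (not isolated), via alkyl diazene 22 (not isolated)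
Conditions: Fe(acac)3 (0.3 equiv), PhSiH3, EtOH (0.01 M), 60 °C; then 80 °C
Reagents that add atoms: none
Why: Hydrogen-atom transfer from an iron hydride to the isopropenyl group gives the tertiary C6 radical, which adds 7-exo-trig to the hydrazone carbon C5; the hydrazinyl radical is reduced by divalent iron and protonated to hydrazide 21, which on warming loses p-toluenesulfinic acid and then N2 through diazene 22, leaving hydrogen on C5. The closest known reaction type is the iron-hydride radical reductive alkylation of unactivated alkenes with ketone N-tosylhydrazones (and the hydromethylation of alkenes through formaldehyde sulfonylhydrazones), applied here to a seven-ring closure. C5 is the only new stereocentre and is fixed by the tether: C6 can reach C5 only across the cyclobutane from the anti (pseudo-axial) position on C10, so C6 ends anti and H syn to the C1–C3 bridge whatever the course of the N2 loss. The step needs hydrogen-atom transfer to the only alkene present and ring closure in preference to reduction of the radical; the 1,3-diaxial-type pre-organisation of chain and hydrazone on the rigid cyclobutane, the gem-dialkyl effect at C6, the reversibility of the hydrogen-atom transfer and high dilution favour closure.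

Step 13
Reactants: 23 1-(tert-butyldimethylsilyloxy)-7-(triethylsilyloxy)longipinan-9-one
Product: 26 8-hydroxy-1-(tert-butyldimethylsilyloxy)-7-(triethylsilyloxy)longipinan-9-one (8-OH trans to 7-OTES), via trimethylsilyl enol ether 24 (not isolated), via α-trimethylsilyloxy ketone 25 (not isolated)
Conditions: Me3SiOTf, Et3N, CH2Cl2, 0 °C; then mCPBA, NaHCO3, CH2Cl2, −20 °C; then citric acid, THF/H2O, 0 °C
Reagents that add atoms: meta-chloroperbenzoic acid, OOC(=O)c1cccc(Cl)c1
Why: Rubottom oxidation: soft enolisation can only go toward C8 (C10 is quaternary) and avoids a free enolate that could expel the β-silyloxy group, and the peracid attacks the enol ether anti to the adjacent C7–OTES, setting the C8 oxygen trans to the C7 oxygen.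

Step 14
Reactants: 26 8-hydroxy-1-(tert-butyldimethylsilyloxy)-7-(triethylsilyloxy)longipinan-9-one
Product: 27 1-(tert-butyldimethylsilyloxy)-7-(triethylsilyloxy)longipinane-8,9-diol (cis-8,9-diol)
Conditions: Zn(BH4)2, Et2O, −20 to 0 °C
Reagents that add atoms: none
Why: Chelation-controlled reduction of the α-hydroxy ketone (zinc chelate of the C8 hydroxyl and the C9 carbonyl) delivers hydride on the face of the C8 hydrogen, away from the C10 methyl, to give the cis (erythro) 8,9-diol.

Step 15
Reactants: 27 1-(tert-butyldimethylsilyloxy)-7-(triethylsilyloxy)longipinane-8,9-diol; 28 angelic acid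
Product: 31 1-(tert-butyldimethylsilyloxy)-7-(triethylsilyloxy)longipinane-8,9-diyl bis[(Z)-2-methylbut-2-enoate], via mixed anhydride 29 (not isolated), via 8-monoangelate 30 (not isolated)
Conditions: 28 (2.5 equiv in all), 2,4,6-trichlorobenzoyl chloride, Et3N, toluene, rt; then 27, 80 °C
Reagents that add atoms: angelic acid (second equivalent), C/C=C(/C)C(=O)O
Why: Two successive Yamaguchi-type esterifications through the mixed anhydride, each consuming one equivalent of angelic acid and run without a nucleophilic pyridine catalyst, should acylate first the C8 hydroxyl and then the neopentyl C9 hydroxyl while keeping the Z (angelate) geometry, and because both hydroxyls end up esterified the order of the two acylations does not affect the product.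

Step 16
Reactants: 31 1-(tert-butyldimethylsilyloxy)-7-(triethylsilyloxy)longipinane-8,9-diyl bis[(Z)-2-methylbut-2-enoate]
Product: 32 1,7-dihydroxylongipinane-8,9-diyl bis[(Z)-2-methylbut-2-enoate]
Conditions: HF·pyridine, pyridine, THF, 0 °C to rt
Reagents that add atoms: none
Why: Buffered acidic fluoride removes both silyl ethers without the basic conditions that would promote acyl migration to the C7 hydroxyl or isomerisation of the angelates.

Step 17
Reactants: 32 1,7-dihydroxylongipinane-8,9-diyl bis[(Z)-2-methylbut-2-enoate]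
Product: 33 7-hydroxy-1-oxolongipinane-8,9-diyl bis[(Z)-2-methylbut-2-enoate] (target)
Conditions: Dess–Martin periodinane, pyridine, CH2Cl2, 0 °C
Reagents that add atoms: none
Why: Dess–Martin oxidation should take the accessible C1 carbinol (both epimers converge on the ketone) and leave the neopentyl C7 hydroxyl, which is flanked by CMe2 and an acyloxy carbon.

**Compound list**

1 | (R)-4-methoxy-2-methyl-4-oxobutanoic acid | C[C@H](CC(=O)OC)C(=O)O | starting material
2 | methyl (R)-4-hydroxy-3-methylbutanoate | C[C@H](CC(=O)OC)CO | intermediate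
3 | 2-(triphenylphosphoranylidene)propanal | CC(C=O)=P(c1ccccc1)(c1ccccc1)c1ccccc1 | starting material
4 | methyl (R)-3-methyl-4-oxobutanoate (not isolated) | C[C@H](CC(=O)OC)C=O | intermediate
5 | methyl (3R,4E)-3,5-dimethyl-6-oxohex-4-enoate | C[C@H](CC(=O)OC)/C=C(\C)C=O | intermediate
6 | methyl (3R,4E)-3,5-dimethylhepta-4,6-dienoate | C[C@H](CC(=O)OC)/C=C(\C)C=C | intermediate
7 | (3R,4E)-3,5-dimethylhepta-4,6-dienal | C[C@H](CC=O)/C=C(\C)C=C | intermediate
8 | ethoxyethyne | CCOC#C | starting material
9 | lithium ethoxyacetylide (not isolated) | [Li]C#COCC | intermediate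
10 | (5R,6E)-1-ethoxy-5,7-dimethylnona-6,8-dien-1-yn-3-ol, both C3 epimers | C[C@H](CC(O)C#COCC)/C=C(\C)C=C | intermediate
11 | tert-butyl{[(5R,6E)-1-ethoxy-5,7-dimethylnona-6,8-dien-1-yn-3-yl]oxy}dimethylsilane | C[C@H](CC(O[Si](C)(C)C(C)(C)C)C#COCC)/C=C(\C)C=C | intermediate
12 | (5R,6E)-3-(tert-butyldimethylsilyloxy)-5,7-dimethylnona-1,6,8-trien-1-one, aldoketene (not isolated) | C[C@H](CC(O[Si](C)(C)C(C)(C)C)C=C=O)/C=C(\C)C=C | intermediate
13 | 2-(tert-butyldimethylsilyloxy)-4,7-dimethyl-7-vinylbicyclo[3.1.1]heptan-6-one; 4-methyl on the side of the carbonyl bridge, 7-methyl syn and 7-vinyl anti to the three-carbon bridge | O=C1[C@@H]2[C@H](C)CC(O[Si](C)(C)C(C)(C)C)[C@H]1[C@]2(C)C=C | intermediate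
14 | 7-acetyl-2-(tert-butyldimethylsilyloxy)-4,7-dimethylbicyclo[3.1.1]heptan-6-one, same configuration as 13 | O=C1[C@@H]2[C@H](C)CC(O[Si](C)(C)C(C)(C)C)[C@H]1[C@]2(C)C(C)=O | intermediate
15 | methacrolein (2-methylprop-2-enal) | CC(=C)C=O | starting material
16 | enol diisopinocampheylborinate of 14 (not isolated) | O=C1[C@@H]2[C@H](C)CC(O[Si](C)(C)C(C)(C)C)[C@H]1[C@]2(C)C(=C)OB([C@@H]3C[C@@H]4C[C@H]([C@H]3C)C4(C)C)[C@@H]3C[C@@H]4C[C@H]([C@H]3C)C4(C)C | intermediate
17 | diisopinocampheylboron aldolate of 18 (not isolated) | O=C1[C@@H]2[C@H](C)CC(O[Si](C)(C)C(C)(C)C)[C@H]1[C@]2(C)C(=O)C[C@@H](OB([C@@H]3C[C@@H]4C[C@H]([C@H]3C)C4(C)C)[C@@H]3C[C@@H]4C[C@H]([C@H]3C)C4(C)C)C(C)=C | intermediate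
18 | 7-[(3R)-3-hydroxy-4-methylpent-4-enoyl]-2-(tert-butyldimethylsilyloxy)-4,7-dimethylbicyclo[3.1.1]heptan-6-one | O=C1[C@@H]2[C@H](C)CC(O[Si](C)(C)C(C)(C)C)[C@H]1[C@]2(C)C(=O)C[C@@H](O)C(C)=C | intermediate
19 | triethylsilyl ether of 18 (7-OTES) | O=C1[C@@H]2[C@H](C)CC(O[Si](C)(C)C(C)(C)C)[C@H]1[C@]2(C)C(=O)C[C@@H](O[Si](CC)(CC)CC)C(C)=C | intermediate
20 | C5 N-tosylhydrazone of 19 (C=N geometry not defined) | Cc1ccc(cc1)S(=O)(=O)NN=C2[C@@H]3[C@H](C)CC(O[Si](C)(C)C(C)(C)C)[C@H]2[C@]3(C)C(=O)C[C@@H](O[Si](CC)(CC)CC)C(C)=C | intermediate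
21 | ring-closed N′-tosylhydrazide, nitrogen on C5 syn to the C1–C3 bridge (not isolated) | C1[C@@H](O[Si](CC)(CC)CC)C(C)(C)[C@@]2(NNS(=O)(=O)c4ccc(C)cc4)[C@@H]3[C@H](C)CC(O[Si](C)(C)C(C)(C)C)[C@H]2[C@]3(C)C1=O | intermediate
22 | C5 monoalkyl diazene (not isolated) | C1[C@@H](O[Si](CC)(CC)CC)C(C)(C)[C@@]2(N=N)[C@@H]3[C@H](C)CC(O[Si](C)(C)C(C)(C)C)[C@H]2[C@]3(C)C1=O | intermediate
23 | 1-(tert-butyldimethylsilyloxy)-7-(triethylsilyloxy)longipinan-9-one | C1[C@@H](O[Si](CC)(CC)CC)C(C)(C)[C@H]2[C@@H]3[C@H](C)CC(O[Si](C)(C)C(C)(C)C)[C@H]2[C@]3(C)C1=O | intermediate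
24 | C8=C9 trimethylsilyl enol ether of 23 (not isolated) | C[Si](C)(C)OC1=C[C@@H](O[Si](CC)(CC)CC)C(C)(C)[C@H]2[C@@H]3[C@H](C)CC(O[Si](C)(C)C(C)(C)C)[C@H]2[C@@]31C | intermediate
25 | 8-(trimethylsilyloxy) derivative of 23 (not isolated) | C[Si](C)(C)O[C@@H]1[C@@H](O[Si](CC)(CC)CC)C(C)(C)[C@H]2[C@@H]3[C@H](C)CC(O[Si](C)(C)C(C)(C)C)[C@H]2[C@]3(C)C1=O | intermediate
26 | 8-hydroxy-1-(tert-butyldimethylsilyloxy)-7-(triethylsilyloxy)longipinan-9-one, 8-OH trans to 7-OTES | O[C@@H]1[C@@H](O[Si](CC)(CC)CC)C(C)(C)[C@H]2[C@@H]3[C@H](C)CC(O[Si](C)(C)C(C)(C)C)[C@H]2[C@]3(C)C1=O | intermediate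
27 | 1-(tert-butyldimethylsilyloxy)-7-(triethylsilyloxy)longipinane-8,9-diol, cis-8,9-diol | O[C@@H]1[C@@H](O[Si](CC)(CC)CC)C(C)(C)[C@H]2[C@@H]3[C@H](C)CC(O[Si](C)(C)C(C)(C)C)[C@H]2[C@]3(C)[C@@H]1O | intermediate
28 | angelic acid, (Z)-2-methylbut-2-enoic acid | C/C=C(/C)C(=O)O | starting material
29 | angelic 2,4,6-trichlorobenzoic anhydride (not isolated) | C/C=C(/C)C(=O)OC(=O)c1c(Cl)cc(Cl)cc1Cl | intermediate
30 | 1-(tert-butyldimethylsilyloxy)-9-hydroxy-7-(triethylsilyloxy)longipinan-8-yl (Z)-2-methylbut-2-enoate, 8-monoangelate of 27 (not isolated) | C/C=C(/C)C(=O)O[C@@H]1[C@@H](O[Si](CC)(CC)CC)C(C)(C)[C@H]2[C@@H]3[C@H](C)CC(O[Si](C)(C)C(C)(C)C)[C@H]2[C@]3(C)[C@@H]1O | intermediate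
31 | 1-(tert-butyldimethylsilyloxy)-7-(triethylsilyloxy)longipinane-8,9-diyl bis[(Z)-2-methylbut-2-enoate] | C/C=C(/C)C(=O)O[C@@H]1[C@@H](O[Si](CC)(CC)CC)C(C)(C)[C@H]2[C@@H]3[C@H](C)CC(O[Si](C)(C)C(C)(C)C)[C@H]2[C@]3(C)[C@@H]1OC(=O)/C(C)=C\C | intermediate
32 | 1,7-dihydroxylongipinane-8,9-diyl bis[(Z)-2-methylbut-2-enoate] | C/C=C(/C)C(=O)O[C@@H]1[C@@H](O)C(C)(C)[C@H]2[C@@H]3[C@H](C)CC(O)[C@H]2[C@]3(C)[C@@H]1OC(=O)/C(C)=C\C | intermediate
33 | 7-hydroxy-1-oxolongipinane-8,9-diyl bis[(Z)-2-methylbut-2-enoate] | C/C=C(/C)C(=O)O[C@@H]1[C@@H](O)C(C)(C)[C@H]2[C@@H]3[C@H](C)CC(=O)[C@H]2[C@]3(C)[C@@H]1OC(=O)/C(C)=C\C | target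

**Step count and risks**

Total step count: 17. Longest linear sequence: 17 steps (1 to 33).

Steps most likely to fail:

1. Step 12. The tertiary C6 radical may be reduced to the isopropyl group before the slow seven-ring closure, or the cyclobutane-bound hydrazinyl radical or sulfonylhydrazide may be diverted before clean loss of sulfinate and N2. Fallback: setting out from 19, condensation with benzyl carbazate would give the carbamate hydrazone F1. The iron-hydride radical cyclisation onto this acyl hydrazone, an alkene–hydrazone coupling that stops at a stable hydrazine, would give the ring-closed N′-benzyloxycarbonyl hydrazine F2, which can be purified and characterised. Hydrogenolysis (H2, Pd/C) would free the alkylhydrazine F3, and N′-tosylation (TsCl, pyridine) would come back to the route at 21, which is decomposed to 23 as in the second stage of step 12. This separates ring closure from nitrogen removal, but it still depends on the same radical ring closure.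

2. Step 7. The ketene may dimerise, may close through an allyl-stabilised zwitterion to a fused or six-membered isomer, or may add with eroded facial selectivity. Fallback: setting out from 7, addition of the lithium enolate of N,N-dimethylacetamide would give the β-hydroxy amide F4, and silylation the amide F5. Tf2O and 2,4,6-collidine in 1,2-dichloroethane would generate the more electrophilic keteniminium triflate F6, whose intramolecular (2+2) cycloaddition at 80 °C would give the cyclobutaniminium triflate F7. Aqueous NaHCO3 hydrolysis would come back to the route at 13.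

3. Step 9. The aldol may show poor facial selectivity at C7 (the sense of induction of the boron reagent on this hindered ketone would have to be confirmed, the antipodal reagent being the alternative), and the chloroborane may reduce or the enolate attack the cyclobutanone. Fallback: setting out from 14, soft enolisation (Me3SiOTf, Et3N) would give the enol silane F8. A Mukaiyama aldol reaction with 15 under a tartrate-derived chiral acyloxyborane catalyst would give the silyl aldolate F9, and mild acid work-up would come back to the route at 18.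

**Further compounds**

F1 | step 12 | C5 N-(benzyloxycarbonyl)hydrazone of 19 | O=C(OCc1ccccc1)NN=C2[C@@H]3[C@H](C)CC(O[Si](C)(C)C(C)(C)C)[C@H]2[C@]3(C)C(=O)C[C@@H](O[Si](CC)(CC)CC)C(C)=C
F2 | step 12 | ring-closed N′-(benzyloxycarbonyl)hydrazine at C5 | C1[C@@H](O[Si](CC)(CC)CC)C(C)(C)[C@@]2(NNC(=O)OCc4ccccc4)[C@@H]3[C@H](C)CC(O[Si](C)(C)C(C)(C)C)[C@H]2[C@]3(C)C1=O
F3 | step 12 | ring-closed C5 alkylhydrazine | C1[C@@H](O[Si](CC)(CC)CC)C(C)(C)[C@@]2(NN)[C@@H]3[C@H](C)CC(O[Si](C)(C)C(C)(C)C)[C@H]2[C@]3(C)C1=O
F4 | step 7 | (5R,6E)-3-hydroxy-N,N,5,7-tetramethylnona-6,8-dienamide, both C3 epimers | C[C@H](CC(O)CC(=O)N(C)C)/C=C(\C)C=C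
F5 | step 7 | tert-butyldimethylsilyl ether of F4 | C[C@H](CC(O[Si](C)(C)C(C)(C)C)CC(=O)N(C)C)/C=C(\C)C=C
F6 | step 7 | keteniminium triflate from F5 | C[C@H](CC(O[Si](C)(C)C(C)(C)C)C=C=[N+](C)C)/C=C(\C)C=C.[O-]S(=O)(=O)C(F)(F)F
F7 | step 7 | N,N-dimethyl cyclobutaniminium triflate corresponding to 13 | C[N+](C)=C1[C@@H]2[C@H](C)CC(O[Si](C)(C)C(C)(C)C)[C@H]1[C@]2(C)C=C.[O-]S(=O)(=O)C(F)(F)F
F8 | step 9 | trimethylsilyl enol ether of 14 | O=C1[C@@H]2[C@H](C)CC(O[Si](C)(C)C(C)(C)C)[C@H]1[C@]2(C)C(=C)O[Si](C)(C)C
F9 | step 9 | trimethylsilyl ether of 18 | O=C1[C@@H]2[C@H](C)CC(O[Si](C)(C)C(C)(C)C)[C@H]1[C@]2(C)C(=O)C[C@@H](O[Si](C)(C)C)C(C)=C
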